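The ratio of addition to transfer at a living end gives the units a chain gains before it dies, so the length turns on what fraction of the free monomer charge a chain meets.

free monomer 0.10 M; transfer agent 1.00 mM; pre-initiator 0.2 mol%; time 8.0 min

* average number of monomer units in a chain (chains begun, living or dead) at 8.0 min
* part of the free monomer that has reacted at 8.0 min

In this flask the pre-initiator releases initiator with a half-life of 0.17 min, longer than the 1.6 s of initiator and the 2.6 s of a living end, so that release is the rate-limiting step and chains start at its pace, decaying with 0.070 s⁻¹. Free monomer meanwhile decays with 0.014 s⁻¹. Integrating the product in closed form, a chain meets on average the fraction 83.3% of the charge. The pre-initiator charge equals 20.0% of the transfer agent charge, so transfer is taken as pseudo-first-order at that charge. This reckoning gives 18.6 units, the met-monomer chain length: one unit plus the addition-to-transfer ratio at the fraction met. The uncatalysed half-life of 0.83 min is short against 8.0 min, and that decay leaves 0.121% of the charge, a conversion of 99.9%.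

The forecast gives 99.9% for the conversion and 18 for the chain, lower than this reckoning, the chain on the ground that “each chain lives only about 4 s against the excess transfer agent”.

The flask gives 18.2 and 99.9%.

    free monomer + initiator → living end + monomer in chains (k1 = 4.3 M⁻¹ s⁻¹)
    free monomer + living end → monomer in chains + living end, rate k2*[living end]*[free monomer] (k2 = 57 M⁻¹ s⁻¹)
    living end + transfer agent → dead chain (k3 = 270 M⁻¹ s⁻¹)
    free monomer → uncatalysed product (k4 = 0.014 s⁻¹)
    pre-initiator → initiator (k5 = 0.070 s⁻¹)

The flask's 18.2 lies just under the met-monomer length of 18.6. The neighbour flask is charged with 2.5 × 10⁻⁴ M of transfer agent, and the same reckoning gives it 71.4 units. The neighbour flask gives 74.3 at a conversion of 99.9%. In the neighbour flask the pre-initiator charge equals 80.0% of the transfer agent charge, and 20% of that transfer agent remains at the end. Monomer in chains in the neighbour flask reaches 14.9% of the free monomer charge, against 3.65% in the original flask, and uncatalysed product in the neighbour flask stands at 85.1%.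

All constants were drawn at random within sensible limits; the result is computed.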